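## Retrosynthetic overview

- The target is reached by acid removal of two MOM ethers from its catechol bis-MOM ether; every other group is already in place at that stage.
- Ring B (the pyran) is opened at O2–C1H2. The 2H-pyran is the closed valence tautomer of the 1-oxatriene O2=C3–C4=C4a–C8a=C1, and C1–C8a=C4a–C8=O is a Morita–Baylis–Hillman (MBH) unit of the ring-A enone. This is the feature that makes the key step possible.
- The oxatriene is made in the same flask by a formal [3+3] union. The ring-A MBH acetate supplies C1, C8a and C4a. A β-keto sulfoxide supplies C4, C3, O2 and the complete (E)-acrylic acid chain. The C4–C4a bond forms by SN2′, then sulfoxide syn-elimination sets the oxidation level.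
- Ring A is bought as 2-methylcyclohex-2-en-1-one. CBS reduction and anti-selective osmylation set C6 and C7, the hindered aryl ester is attached early, and oxidation/dehydrogenation plus Baylis–Hillman hydroxymethylation give the acetate.
- Ring order: ring A from the start, ring B in step 17, then deprotection. The aroyl chloride comes from 2,3,4-trimethoxy-6-methylbenzaldehyde; the sulfoxide acid from a chloro keto ylide and glyoxylic acid.

Key step: step 17

Remark: the β-keto sulfoxide partner is used as the racemate at sulfur, because that centre is expelled in the key step; locants C1, O2, C3, C4, C4a, C5–C8 and C8a are the 1H-isochromene positions of the target.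

## Route

**Aryl fragment**

Step 1
Reactants: 1 2,3,4-trimethoxy-6-methylbenzaldehyde
Product: 2 2,3,4-trihydroxy-6-methylbenzaldehyde
Conditions: BBr3 (4 equiv), CH2Cl2, −78 °C to rt; then H2O
Reagents that add atoms: none
Why: Lewis-acid cleavage of aryl methyl ethers (BBr3 demethylation) should remove all three methyl groups while the aldehyde survives as its boron complex until aqueous work-up.

Step 2
Reactants: 2 2,3,4-trihydroxy-6-methylbenzaldehyde
Product: 3 2-hydroxy-3,4-bis(methoxymethoxy)-6-methylbenzaldehyde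
Conditions: MOMCl (2.1 equiv), i-Pr2NEt, CH2Cl2, 0 °C
Reagents that add atoms: chloromethyl methyl ether, COCCl
Why: Williamson-type O-alkylation should take the 3- and 4-hydroxyl groups, because the 2-hydroxyl is locked in a hydrogen bond to the formyl group and is the least nucleophilic.

Step 3
Reactants: 3 2-hydroxy-3,4-bis(methoxymethoxy)-6-methylbenzaldehyde
Product: 4 2-methoxy-3,4-bis(methoxymethoxy)-6-methylbenzaldehyde
Conditions: MeI, K2CO3, DMF, 40 °C
Reagents that add atoms: iodomethane, CI
Why: Williamson O-methylation of the remaining chelated phenol as its potassium phenoxide should be clean since no other acidic site is left.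

Step 4
Reactants: 4 2-methoxy-3,4-bis(methoxymethoxy)-6-methylbenzaldehyde
Product: 5 2-methoxy-3,4-bis(methoxymethoxy)-6-methylbenzoic acid
Conditions: NaClO2, NaH2PO4, 2-methylbut-2-ene, t-BuOH/H2O, rt
Reagents that add atoms: sodium chlorite, [Na+].[O-]Cl=O
Why: Pinnick oxidation converts hindered aryl aldehydes to acids at a buffered pH that the MOM acetals tolerate, with the alkene scavenging hypochlorite.

Step 5
Reactants: 5 2-methoxy-3,4-bis(methoxymethoxy)-6-methylbenzoic acid
Product: 6 2-methoxy-3,4-bis(methoxymethoxy)-6-methylbenzoyl chloride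
Conditions: 1-chloro-N,N,2-trimethylprop-1-en-1-amine (1.2 equiv), CH2Cl2, 0 °C to rt; used crude
Reagents that add atoms: 1-chloro-N,N,2-trimethylprop-1-en-1-amine, CC(C)=C(Cl)N(C)C
Why: acid chloride formation with an α-chloroenamine is neutral and releases no HCl, so the acid-labile MOM groups should survive.

**β-Keto sulfoxide fragment**

Step 6
Reactants: 7 1-chloro-3-(triphenyl-λ5-phosphanylidene)propan-2-one
Product: 8 1-(phenylsulfanyl)-3-(triphenyl-λ5-phosphanylidene)propan-2-one
Conditions: PhSH, Et3N, CH2Cl2, 0 °C to rt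
Reagents that add atoms: thiophenol, Sc1ccccc1
Why: SN2 displacement of the α-chloro ketone chloride by thiolate should proceed without touching the stabilised acyl ylide, which is restored by the amine base.

Step 7
Reactants: 8 1-(phenylsulfanyl)-3-(triphenyl-λ5-phosphanylidene)propan-2-one
Product: 9 (2E)-4-oxo-5-(phenylsulfanyl)pent-2-enoic acid
Conditions: glyoxylic acid monohydrate, CH2Cl2, rt; acid–base extraction
Reagents that add atoms: glyoxylic acid monohydrate, OC(O)C(O)=O
Why: Wittig olefination of a stabilised acyl ylide with the very electrophilic glyoxylic aldehyde should give the 4-oxo-2-enoic acid with the E alkene, as is usual for stabilised ylides.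

Step 8
Reactants: 9 (2E)-4-oxo-5-(phenylsulfanyl)pent-2-enoic acid
Product: 10 (2E)-4-oxo-5-(phenylsulfinyl)pent-2-enoic acid (racemic at sulfur)
Conditions: NaIO4 (1.05 equiv), MeOH/H2O, 0 °C
Reagents that add atoms: sodium periodate, [Na+].[O-]I(=O)(=O)=O
Why: periodate oxidation of a sulfide stops at the sulfoxide and does not attack the electron-poor alkene; the product has no β-hydrogen syn-elimination path and should be storable.

**Ring A and assembly**

Step 9
Reactants: 11 2-methylcyclohex-2-en-1-one
Product: 12 (1R)-2-methylcyclohex-2-en-1-ol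
Conditions: (S)-2-methyl-CBS-oxazaborolidine (10 mol%), BH3·SMe2, THF, −20 °C
Reagents that add atoms: none
Why: CBS reduction, in which the α-methylalkenyl arm acts as the large group of the ketone–catalyst–borane complex, so hydride is delivered to the face that gives the R carbinol (this centre is oxidised away later but steers the dihydroxylation).

Step 10
Reactants: 12 (1R)-2-methylcyclohex-2-en-1-ol
Product: 13 tert-butyl(dimethyl){[(1R)-2-methylcyclohex-2-en-1-yl]oxy}silane
Conditions: TBSCl, imidazole, DMF, rt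
Reagents that add atoms: tert-butyl(chloro)dimethylsilane, CC(C)(C)[Si](C)(C)Cl
Why: standard silylation of a secondary allylic alcohol, giving the bulky allylic ether needed for facial control in the next step.

Step 11
Reactants: 13 tert-butyl(dimethyl){[(1R)-2-methylcyclohex-2-en-1-yl]oxy}silane
Product: 14 (1R,2R,3R)-3-{[tert-butyl(dimethyl)silyl]oxy}-2-methylcyclohexane-1,2-diol
Conditions: K2OsO4·2H2O (2 mol%), NMO, acetone/H2O, rt
Reagents that add atoms: 4-methylmorpholine N-oxide, C[N+]1([O-])CCOCC1; water, O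
Why: Upjohn dihydroxylation, in which A(1,2) strain with the 2-methyl group keeps the allylic OTBS group pseudoaxial, so OsO4 should add syn on the face anti to it and set C1 and C2 of the diol (C6 and C7 of the target) relative to the CBS-derived centre.

Step 12
Reactants: 14 (1R,2R,3R)-3-{[tert-butyl(dimethyl)silyl]oxy}-2-methylcyclohexane-1,2-diol; 6 2-methoxy-3,4-bis(methoxymethoxy)-6-methylbenzoyl chloride
Product: 15 (1R,2R,3R)-3-{[tert-butyl(dimethyl)silyl]oxy}-2-hydroxy-2-methylcyclohexyl 2-methoxy-3,4-bis(methoxymethoxy)-6-methylbenzoate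
Conditions: DMAP, Et3N, CH2Cl2, 0 to 40 °C
Reagents that add atoms: none
Why: DMAP-catalysed acylation should take the only secondary hydroxyl, the tertiary one being too hindered for the di-ortho-substituted acylpyridinium; the configuration at the carbinol carbon is retained.

Step 13
Reactants: 15 (1R,2R,3R)-3-{[tert-butyl(dimethyl)silyl]oxy}-2-hydroxy-2-methylcyclohexyl 2-methoxy-3,4-bis(methoxymethoxy)-6-methylbenzoate
Product: 16 (1R,2S,3R)-2,3-dihydroxy-2-methylcyclohexyl 2-methoxy-3,4-bis(methoxymethoxy)-6-methylbenzoate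
Conditions: HF·pyridine, pyridine, THF, 0 °C to rt
Reagents that add atoms: none
Why: fluoride desilylation under buffered, non-basic conditions should free the secondary alcohol without acyl migration or loss of the aryl MOM ethers (the descriptor at C2 changes only through the priority rules).

Step 14
Reactants: 16 (1R,2S,3R)-2,3-dihydroxy-2-methylcyclohexyl 2-methoxy-3,4-bis(methoxymethoxy)-6-methylbenzoate
Product: 18 (1R,6R)-6-hydroxy-6-methyl-5-oxocyclohex-3-en-1-yl 2-methoxy-3,4-bis(methoxymethoxy)-6-methylbenzoate, via ketone 17 (not isolated)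
Conditions: IBX (1.5 equiv), DMSO, rt; then IBX·4-methoxypyridine N-oxide complex (2 equiv), DMSO, rt
Reagents that add atoms: none
Why: IBX oxidation of the secondary alcohol (1,2-diols are not cleaved) followed by IBX dehydrogenation of the ketone, which can only enolise towards its single α-CH2 because the other α-carbon is quaternary, should give the enone; room temperature avoids benzylic oxidation of the aryl methyl group.

Step 15
Reactants: 18 (1R,6R)-6-hydroxy-6-methyl-5-oxocyclohex-3-en-1-yl 2-methoxy-3,4-bis(methoxymethoxy)-6-methylbenzoate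
Product: 19 (1R,6R)-6-hydroxy-4-(hydroxymethyl)-6-methyl-5-oxocyclohex-3-en-1-yl 2-methoxy-3,4-bis(methoxymethoxy)-6-methylbenzoate
Conditions: aq. CH2O (37%), DMAP (0.3 equiv), THF/H2O, rt
Reagents that add atoms: formaldehyde, C=O
Why: Morita–Baylis–Hillman hydroxymethylation of a cyclohexenone with an unsubstituted β-CH, in which DMAP adds at the β-carbon, the enolate traps formaldehyde at the α-carbon and DMAP is expelled.

Step 16
Reactants: 19 (1R,6R)-6-hydroxy-4-(hydroxymethyl)-6-methyl-5-oxocyclohex-3-en-1-yl 2-methoxy-3,4-bis(methoxymethoxy)-6-methylbenzoate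
Product: 20 (1R,6R)-4-[(acetyloxy)methyl]-6-hydroxy-6-methyl-5-oxocyclohex-3-en-1-yl 2-methoxy-3,4-bis(methoxymethoxy)-6-methylbenzoate
Conditions: Ac2O (1.2 equiv), pyridine, CH2Cl2, 0 °C
Reagents that add atoms: acetic anhydride, CC(=O)OC(C)=O
Why: acetylation without DMAP should be selective for the primary allylic alcohol over the tertiary α-ketol hydroxyl.

Step 17
Reactants: 20 (1R,6R)-4-[(acetyloxy)methyl]-6-hydroxy-6-methyl-5-oxocyclohex-3-en-1-yl 2-methoxy-3,4-bis(methoxymethoxy)-6-methylbenzoate; 10 (2E)-4-oxo-5-(phenylsulfinyl)pent-2-enoic acid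
Product: 23 (2E)-3-[(6R,7R)-7-hydroxy-6-{[2-methoxy-3,4-bis(methoxymethoxy)-6-methylbenzoyl]oxy}-7-methyl-8-oxo-5,6,7,8-tetrahydro-1H-isochromen-3-yl]prop-2-enoic acid, via methylidene ketone sulfoxide 21 (not isolated), via cross-conjugated dienone 22 (not isolated)
Conditions: 10 (1.3 equiv), Cs2CO3 (2.8 equiv), MeCN, 0 °C to rt; then AcOH, PhMe (0.01 M), 80 °C
Reagents that add atoms: none
Why: Proposed new method: a formal [3+3] annulation in which the cesium dianion of 10 adds through its sulfinyl-stabilised carbon to C4a of 20 with E1cB loss of acetate (SN2′) to give the 2-methylidene ketone 21, the α-sulfinyl ketone then loses PhSOH by thermal syn-elimination towards its only β-hydrogen (C4a–H) to give the dienone 22, and 22, a 1-oxatriene O2=C3–C4=C4a–C8a=C1, closes by thermal oxa-6π electrocyclisation. The closest known reaction types are the base-mediated SN2′ alkylation of cyclic Morita–Baylis–Hillman acetates by 1,3-dicarbonyl C–H acids, the alkylation/dehydrosulfinylation route from β-keto sulfoxides to enones and the Knoevenagel/oxa-6π synthesis of 2H-pyrans. Ring B is the only ring closed, by a disrotatory 6π electrocyclic (formally 6-endo) bond formation between the ketone oxygen O2 and the exocyclic methylidene carbon C1. No new stereocentre is created: C4a, the sulfinyl carbon and sulfur are stereogenic only in 21 and are all flattened or expelled, while C6 and C7 are not touched under the weakly basic, then neutral conditions. The step needs C–C bond formation at the ring β-carbon C4a and not at the CH2OAc carbon, which the absence of a nucleophilic amine catalyst and the irreversible acetate loss after conjugate addition secure; a single elimination direction, which the lack of any other β-hydrogen secures; and the cyclisation-competent C4=C4a geometry, which dienol-mediated equilibration supplies and the irreversible closure to the doubly vinylogous ester O2–C3=C4–C4a=C8a–C8=O drains. The carboxylate form of 10 should also suppress self-Michael addition of the acylacrylate, and high dilution should suppress dimerisation of 21 and 22.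

Step 18
Reactants: 23 (2E)-3-[(6R,7R)-7-hydroxy-6-{[2-methoxy-3,4-bis(methoxymethoxy)-6-methylbenzoyl]oxy}-7-methyl-8-oxo-5,6,7,8-tetrahydro-1H-isochromen-3-yl]prop-2-enoic acid
Product: 24 (2E)-3-[(6R,7R)-6-[(3,4-dihydroxy-2-methoxy-6-methylbenzoyl)oxy]-7-hydroxy-7-methyl-8-oxo-5,6,7,8-tetrahydro-1H-isochromen-3-yl]prop-2-enoic acid (CNP0446308.2)
Conditions: TFA/CH2Cl2 (1:4), H2O (5 equiv), 0 °C
Reagents that add atoms: none
Why: acid-catalysed acetal cleavage should remove both aryl MOM ethers, while the hindered aryl ester, the tertiary α-ketol and the push–pull dienyl ether of ring B are expected to tolerate cold dilute TFA.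

## Compound list

1 | 2,3,4-trimethoxy-6-methylbenzaldehyde | COc1cc(C)c(C=O)c(OC)c1OC | starting material
2 | 2,3,4-trihydroxy-6-methylbenzaldehyde | Cc1cc(O)c(O)c(O)c1C=O | intermediate
3 | 2-hydroxy-3,4-bis(methoxymethoxy)-6-methylbenzaldehyde | COCOc1cc(C)c(C=O)c(O)c1OCOC | intermediate
4 | 2-methoxy-3,4-bis(methoxymethoxy)-6-methylbenzaldehyde | COc1c(OCOC)c(OCOC)cc(C)c1C=O | intermediate
5 | 2-methoxy-3,4-bis(methoxymethoxy)-6-methylbenzoic acid | COc1c(OCOC)c(OCOC)cc(C)c1C(=O)O | intermediate
6 | 2-methoxy-3,4-bis(methoxymethoxy)-6-methylbenzoyl chloride | COc1c(OCOC)c(OCOC)cc(C)c1C(Cl)=O | intermediate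
7 | 1-chloro-3-(triphenyl-λ5-phosphanylidene)propan-2-one | ClCC(=O)C=P(c1ccccc1)(c1ccccc1)c1ccccc1 | starting material
8 | 1-(phenylsulfanyl)-3-(triphenyl-λ5-phosphanylidene)propan-2-one | O=C(CSc1ccccc1)C=P(c1ccccc1)(c1ccccc1)c1ccccc1 | intermediate
9 | (2E)-4-oxo-5-(phenylsulfanyl)pent-2-enoic acid | OC(=O)/C=C/C(=O)CSc1ccccc1 | intermediate
10 | (2E)-4-oxo-5-(phenylsulfinyl)pent-2-enoic acid, racemic at sulfur | OC(=O)/C=C/C(=O)CS(=O)c1ccccc1 | intermediate
11 | 2-methylcyclohex-2-en-1-one | CC1=CCCCC1=O | starting material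
12 | (1R)-2-methylcyclohex-2-en-1-ol | CC1=CCCC[C@H]1O | intermediate
13 | tert-butyl(dimethyl){[(1R)-2-methylcyclohex-2-en-1-yl]oxy}silane | CC1=CCCC[C@H]1O[Si](C)(C)C(C)(C)C | intermediate
14 | (1R,2R,3R)-3-{[tert-butyl(dimethyl)silyl]oxy}-2-methylcyclohexane-1,2-diol | O[C@@H]1CCC[C@@H](O[Si](C)(C)C(C)(C)C)[C@]1(C)O | intermediate
15 | (1R,2R,3R)-3-{[tert-butyl(dimethyl)silyl]oxy}-2-hydroxy-2-methylcyclohexyl 2-methoxy-3,4-bis(methoxymethoxy)-6-methylbenzoate | COc1c(OCOC)c(OCOC)cc(C)c1C(=O)O[C@@H]1CCC[C@@H](O[Si](C)(C)C(C)(C)C)[C@]1(C)O | intermediate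
16 | (1R,2S,3R)-2,3-dihydroxy-2-methylcyclohexyl 2-methoxy-3,4-bis(methoxymethoxy)-6-methylbenzoate | COc1c(OCOC)c(OCOC)cc(C)c1C(=O)O[C@@H]1CCC[C@@H](O)[C@]1(C)O | intermediate
17 | (1R,2R)-2-hydroxy-2-methyl-3-oxocyclohexyl 2-methoxy-3,4-bis(methoxymethoxy)-6-methylbenzoate | COc1c(OCOC)c(OCOC)cc(C)c1C(=O)O[C@@H]1CCCC(=O)[C@]1(C)O | intermediate
18 | (1R,6R)-6-hydroxy-6-methyl-5-oxocyclohex-3-en-1-yl 2-methoxy-3,4-bis(methoxymethoxy)-6-methylbenzoate | COc1c(OCOC)c(OCOC)cc(C)c1C(=O)O[C@@H]1CC=CC(=O)[C@]1(C)O | intermediate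
19 | (1R,6R)-6-hydroxy-4-(hydroxymethyl)-6-methyl-5-oxocyclohex-3-en-1-yl 2-methoxy-3,4-bis(methoxymethoxy)-6-methylbenzoate | COc1c(OCOC)c(OCOC)cc(C)c1C(=O)O[C@@H]1CC=C(CO)C(=O)[C@]1(C)O | intermediate
20 | (1R,6R)-4-[(acetyloxy)methyl]-6-hydroxy-6-methyl-5-oxocyclohex-3-en-1-yl 2-methoxy-3,4-bis(methoxymethoxy)-6-methylbenzoate | COc1c(OCOC)c(OCOC)cc(C)c1C(=O)O[C@@H]1CC=C(COC(C)=O)C(=O)[C@]1(C)O | intermediate
21 | (1R,2R)-5-[(3E)-4-carboxy-2-oxo-1-(phenylsulfinyl)but-3-en-1-yl]-2-hydroxy-2-methyl-4-methylidene-3-oxocyclohexyl 2-methoxy-3,4-bis(methoxymethoxy)-6-methylbenzoate, mixture at ring C5, the sulfinyl carbon and sulfur | COc1c(OCOC)c(OCOC)cc(C)c1C(=O)O[C@@H]1CC(C(C(=O)/C=C/C(=O)O)S(=O)c2ccccc2)C(=C)C(=O)[C@]1(C)O | intermediate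
22 | (1R,2R,5Z)-5-[(3E)-4-carboxy-2-oxobut-3-en-1-ylidene]-2-hydroxy-2-methyl-4-methylidene-3-oxocyclohexyl 2-methoxy-3,4-bis(methoxymethoxy)-6-methylbenzoate | COc1c(OCOC)c(OCOC)cc(C)c1C(=O)O[C@@H]1C/C(=C/C(=O)/C=C/C(=O)O)C(=C)C(=O)[C@]1(C)O | intermediate
23 | (2E)-3-[(6R,7R)-7-hydroxy-6-{[2-methoxy-3,4-bis(methoxymethoxy)-6-methylbenzoyl]oxy}-7-methyl-8-oxo-5,6,7,8-tetrahydro-1H-isochromen-3-yl]prop-2-enoic acid | COc1c(OCOC)c(OCOC)cc(C)c1C(=O)O[C@@H]1CC2=C(COC(/C=C/C(=O)O)=C2)C(=O)[C@]1(C)O | intermediate
24 | (2E)-3-[(6R,7R)-6-[(3,4-dihydroxy-2-methoxy-6-methylbenzoyl)oxy]-7-hydroxy-7-methyl-8-oxo-5,6,7,8-tetrahydro-1H-isochromen-3-yl]prop-2-enoic acid | COc1c(O)c(O)cc(C)c1C(=O)O[C@@H]1CC2=C(COC(/C=C/C(=O)O)=C2)C(=O)[C@]1(C)O | target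

## Step count and risk

Total step count: 18. Longest linear sequence: 12 steps (steps 1–5, then 12–18).

Steps most likely to fail:

1. **Step 17 (proposed new method).** The carbanion may attack the acetoxymethyl carbon or add a second time; the methylidene ketone may dimerise before the sulfoxide eliminates; the sulfenic acid may add back to an acceptor. The fallback uses known reaction types, sets out from 19 and comes back at 23. Heating 19 with 2-methoxypropene and catalytic pyridinium p-toluenesulfonate (PhMe, 110 °C) should give, by Saucy–Marbet ketal Claisen rearrangement of the allyl isopropenyl ether, (1R,2R)-2-hydroxy-2-methyl-4-methylidene-3-oxo-5-(2-oxopropyl)cyclohexyl 2-methoxy-3,4-bis(methoxymethoxy)-6-methylbenzoate F1. Dehydrogenation with the IBX·4-methoxypyridine N-oxide complex at the only α-CH2/β-CH pair of F1 should give (1R,2R,5Z)-2-hydroxy-2-methyl-4-methylidene-3-oxo-5-(2-oxopropylidene)cyclohexyl 2-methoxy-3,4-bis(methoxymethoxy)-6-methylbenzoate F2, which should close by the same oxa-6π mode to (6R,7R)-7-hydroxy-3,7-dimethyl-8-oxo-5,6,7,8-tetrahydro-1H-isochromen-6-yl 2-methoxy-3,4-bis(methoxymethoxy)-6-methylbenzoate F3. Vinylogous aldol condensation of the activated 3-methyl group of F3 with glyoxylic acid monohydrate (pyrrolidine, AcOH, THF, 50 °C) should then give 23.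

2. **Step 14.** Dehydrogenation may stall at ketone 17, or oxidation may spread to the benzylic methyl group of the electron-rich arene. The fallback sets out from 16 and comes back at 18. Dess–Martin oxidation should give 17, isolated this time. TMSOTf/Et3N should give (1R,2R)-2-methyl-2,3-bis[(trimethylsilyl)oxy]cyclohex-3-en-1-yl 2-methoxy-3,4-bis(methoxymethoxy)-6-methylbenzoate F4. Saegusa–Ito oxidation (Pd(OAc)2, MeCN, rt) should give (1R,6R)-6-methyl-5-oxo-6-[(trimethylsilyl)oxy]cyclohex-3-en-1-yl 2-methoxy-3,4-bis(methoxymethoxy)-6-methylbenzoate F5, and aqueous citric acid in THF should release 18.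

3. **Step 12.** Acyl transfer from the di-ortho-substituted acyl chloride to a hindered secondary alcohol may be slow, so that decomposition of the acyl chloride or acylation at the tertiary oxygen competes. The fallback activates the nucleophile instead of the electrophile; it sets out from 14 (with 6) and comes back at 15. Bu2SnO (PhMe, reflux, water removal) should give the dibutylstannylene acetal of 14 (2,2-dibutyl-1,3,2-dioxastannolane across the cis-1,2-diol) F6, whose secondary tin alkoxide should be acylated by 6 at rt to give 15 after aqueous work-up.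

Further compounds
F1 | step 17 | (1R,2R)-2-hydroxy-2-methyl-4-methylidene-3-oxo-5-(2-oxopropyl)cyclohexyl 2-methoxy-3,4-bis(methoxymethoxy)-6-methylbenzoate, both epimers at ring C5 | COc1c(OCOC)c(OCOC)cc(C)c1C(=O)O[C@@H]1CC(CC(C)=O)C(=C)C(=O)[C@]1(C)O
F2 | step 17 | (1R,2R,5Z)-2-hydroxy-2-methyl-4-methylidene-3-oxo-5-(2-oxopropylidene)cyclohexyl 2-methoxy-3,4-bis(methoxymethoxy)-6-methylbenzoate | COc1c(OCOC)c(OCOC)cc(C)c1C(=O)O[C@@H]1C/C(=C/C(C)=O)C(=C)C(=O)[C@]1(C)O
F3 | step 17 | (6R,7R)-7-hydroxy-3,7-dimethyl-8-oxo-5,6,7,8-tetrahydro-1H-isochromen-6-yl 2-methoxy-3,4-bis(methoxymethoxy)-6-methylbenzoate | COc1c(OCOC)c(OCOC)cc(C)c1C(=O)O[C@@H]1CC2=C(COC(C)=C2)C(=O)[C@]1(C)O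
F4 | step 14 | (1R,2R)-2-methyl-2,3-bis[(trimethylsilyl)oxy]cyclohex-3-en-1-yl 2-methoxy-3,4-bis(methoxymethoxy)-6-methylbenzoate | COc1c(OCOC)c(OCOC)cc(C)c1C(=O)O[C@@H]1CCC=C(O[Si](C)(C)C)[C@]1(C)O[Si](C)(C)C
F5 | step 14 | (1R,6R)-6-methyl-5-oxo-6-[(trimethylsilyl)oxy]cyclohex-3-en-1-yl 2-methoxy-3,4-bis(methoxymethoxy)-6-methylbenzoate | COc1c(OCOC)c(OCOC)cc(C)c1C(=O)O[C@@H]1CC=CC(=O)[C@]1(C)O[Si](C)(C)C
F6 | step 12 | dibutylstannylene acetal of 14 (2,2-dibutyl-1,3,2-dioxastannolane across the cis-1,2-diol) | CCCC[Sn]1(CCCC)O[C@@H]2CCC[C@@H](O[Si](C)(C)C(C)(C)C)[C@]2(C)O1
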